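**Plan**

- Retrosynthetic cuts, in order: the four O–protecting-group bonds; C5–O and C7–O (back to C–F); O1–C8a (opens ring C to a 2-prenyl-1,3-diketone); C3–C4 (aryl ketone + 2,4,6-trifluorobenzoyl chloride); C2–C1' (Weinreb amide + ring B aryllithium); C3'–CH2 (prenyl bromide).
- Enabling feature: on ring A the oxygens O1 (on C8a), O5 and O7 are mutually meta, and each is ortho or para to the C4 carbonyl. Ring A plus C4 is therefore a disguised 2,4,6-trifluorobenzoyl group, and every ring A C–O bond can come from SNAr activated by that one carbonyl.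
- Forward: rings A and B are bought. Ring B (2-methoxyhydroquinone) is protected, iodinated at C3', brominated at C1', prenylated and acylated. The chain is joined C1'–C2, then C3–C4. Ring C is the only ring made and closes in step 9, after which the two spare fluorines become oxygens and all phenols are freed.
- The C3 prenyl group arrives inside the 5-methylhex-4-enoyl chain (Johnson–Claisen), so the diketone is never alkylated.
- Stereochemistry: the target has no stereocentre and no E/Z alkene. The one stereocentre of the diketone is racemic, enolisable and erased on ring closure.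

Key step: step 9

Remark: diketone 19 is racemic and enolisable, so its SMILES carries no stereodescriptor, and the enolate geometries drawn (Z) are the expected ones and have no consequence.
Remark: in step 10 the C7 fluorine is drawn as the first to leave, and the order of the two displacements does not affect the outcome.

Step 1
Reactants: 1 2-methylbut-3-en-2-ol; 2 triethyl orthoacetate
Product: 4 ethyl 5-methylhex-4-enoate, via ketene acetal 3 (not isolated)
Conditions: 2 (excess), EtCO2H (cat.), 140 °C, EtOH distilled off
Reagents that add atoms: none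
Why: Johnson–Claisen (orthoester Claisen) rearrangement, in which acid-catalysed exchange and loss of ethanol give ketene acetal 3, whose [3,3] shift forms the new C–C bond at the unsubstituted vinyl terminus and leaves the Me2C=CH alkene, which has no E/Z isomers.

Step 2
Reactants: 4 ethyl 5-methylhex-4-enoate
Product: 5 N-methoxy-N,5-dimethylhex-4-enamide
Conditions: MeNH(OMe)·HCl, iPrMgCl, THF, –20 → 0 °C; aq NH4Cl
Reagents that add atoms: N,O-dimethylhydroxylamine hydrochloride, CNOC.Cl
Why: Direct ester-to-Weinreb-amide aminolysis by the chloromagnesium amide made in the flask, a standard transformation that leaves the isolated alkene untouched.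

Step 3
Reactants: 6 2-methoxyhydroquinone
Product: 7 2-methoxy-1,4-bis(methoxymethoxy)benzene
Conditions: MOMCl, iPr2NEt, CH2Cl2, 0 °C → rt, Ar
Reagents that add atoms: chloromethyl methyl ether, COCCl
Why: Williamson-type O-alkylation of both phenols gives base-stable acetal ethers that mask the oxidation-prone hydroquinone and later direct lithiation.

Step 4
Reactants: 7 2-methoxy-1,4-bis(methoxymethoxy)benzene
Product: 9 2-iodo-3-methoxy-1,4-bis(methoxymethoxy)benzene, via aryllithium 8 (not isolated)
Conditions: n-BuLi, THF, 0 °C; I2, –78 °C → rt; aq Na2S2O3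
Reagents that add atoms: iodine, II
Why: Directed ortho-metalation, in which the CH between the OMe and an OMOM group is acidified and chelated from both sides (cooperative 1,3-directing groups, as in 1,2,4-trialkoxybenzenes), so lithiation and iodine quench mark the future C3'.

Step 5
Reactants: 9 2-iodo-3-methoxy-1,4-bis(methoxymethoxy)benzene
Product: 10 1-bromo-3-iodo-4-methoxy-2,5-bis(methoxymethoxy)benzene
Conditions: NBS, MeCN, 0 °C, dark
Reagents that add atoms: N-bromosuccinimide, O=C1CCC(=O)N1Br
Why: Electrophilic aromatic bromination goes to the free position para to OMe and ortho to an OMOM group (future C1'), which is activated by two oxygens while the other CH has only one, as in 3-substituted 1,2,4-trialkoxybenzenes, and running it before any prenyl group is present keeps NBS away from alkenes.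

Step 6
Reactants: 10 1-bromo-3-iodo-4-methoxy-2,5-bis(methoxymethoxy)benzene; 11 prenyl bromide
Product: 13 1-bromo-4-methoxy-2,5-bis(methoxymethoxy)-3-(3-methylbut-2-enyl)benzene, via arylmagnesium chloride 12 (not isolated)
Conditions: iPrMgCl·LiCl, THF, –30 °C; CuBr·SMe2 (10 mol %), 11, –30 → 0 °C
Reagents that add atoms: none
Why: Halogen–magnesium exchange followed by copper-catalysed allylic substitution, in which iodine exchanges far faster than bromine and the carbanion is flanked by two chelating oxygens, so only C3' is metalated, and attack at the unsubstituted terminus of 11 (SN2) gives the linear prenyl group.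

Step 7
Reactants: 13 1-bromo-4-methoxy-2,5-bis(methoxymethoxy)-3-(3-methylbut-2-enyl)benzene; 5 N-methoxy-N,5-dimethylhex-4-enamide
Product: 15 1-[4-methoxy-2,5-bis(methoxymethoxy)-3-(3-methylbut-2-enyl)phenyl]-5-methylhex-4-en-1-one, via aryllithium 14 (not isolated)
Conditions: n-BuLi, THF, –78 °C; 5, –78 → 0 °C; aq NH4Cl
Reagents that add atoms: none
Why: Bromine–lithium exchange at –78 °C outruns deprotonation of the benzylic–allylic CH2, and the Weinreb ketone synthesis forms the C1'–C2 bond without over-addition.

Step 8
Reactants: 15 1-[4-methoxy-2,5-bis(methoxymethoxy)-3-(3-methylbut-2-enyl)phenyl]-5-methylhex-4-en-1-one; 16 2,4,6-trifluorobenzoyl chloride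
Product: 19 1-[4-methoxy-2,5-bis(methoxymethoxy)-3-(3-methylbut-2-enyl)phenyl]-2-(3-methylbut-2-enyl)-3-(2,4,6-trifluorophenyl)propane-1,3-dione (racemic), via lithium enolate 17 (not isolated), via bromomagnesium enolate 18 (not isolated)
Conditions: LiN(SiMe3)2 (2.2 equiv), THF, –78 °C; MgBr2·OEt2 (2.2 equiv), –78 → –40 °C; 16, –78 → 0 °C; aq NH4Cl
Reagents that add atoms: none
Why: Claisen-type C-acylation of a ketone enolate, in which the oxygen of magnesium enolate 18 is tightly bound so that carbon attacks the very electrophilic aroyl chloride (C3–C4 bond), the second equivalent of amide base takes up the acidic proton of the product, and the new stereocentre forms racemic, which is harmless because it is lost in step 9.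

Step 9
Reactants: 19 1-[4-methoxy-2,5-bis(methoxymethoxy)-3-(3-methylbut-2-enyl)phenyl]-2-(3-methylbut-2-enyl)-3-(2,4,6-trifluorophenyl)propane-1,3-dione
Product: 21 5,7-difluoro-2-[4-methoxy-2,5-bis(methoxymethoxy)-3-(3-methylbut-2-enyl)phenyl]-3-(3-methylbut-2-enyl)chromen-4-one, via potassium enolate 20 (not isolated)
Conditions: K2CO3 (3 equiv), dry DMF (0.05 M), rt → 60 °C
Reagents that add atoms: none
Why: K2CO3 removes the proton between the two carbonyls, and in the U-shaped enolate 20 the oxygen on the ring B side adds to a fluorine-bearing carbon ortho to the ring A carbonyl, giving a Meisenheimer-type sigma complex whose charge is taken up by the C4 carbonyl and held inductively by the two remaining fluorines before fluoride leaves. The closest known reaction is the base-mediated intramolecular SNAr O-arylation of 1-(2-haloaryl)-1,3-diketones to chromones and flavones. Ring C closes as a six-membered ring through the O1–C8a bond, formally a 6-endo-trig addition–elimination because the C8a=C4a bond that accepts the charge lies inside the new ring. No stereocentre is formed, and the racemic one of 19 becomes the sp2 carbon C3. The step needs O- over C-arylation, ortho over para fluoride loss and ring closure over intermolecular attack: the enolate carbon and the para C–F cannot be reached through any unstrained cyclic transition state, the two ortho fluorines are equivalent so that a single chromone can form, and dilution favours the intramolecular path. Dry carbonate at or below 60 °C avoids retro-Claisen cleavage and Me2NH release from DMF, and leaves the MOM ethers, the methyl ether and both prenyl groups alone.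

Step 10
Reactants: 21 5,7-difluoro-2-[4-methoxy-2,5-bis(methoxymethoxy)-3-(3-methylbut-2-enyl)phenyl]-3-(3-methylbut-2-enyl)chromen-4-one
Product: 23 2-[4-methoxy-2,5-bis(methoxymethoxy)-3-(3-methylbut-2-enyl)phenyl]-3-(3-methylbut-2-enyl)-5,7-bis[2-(trimethylsilyl)ethoxy]chromen-4-one, via 5-fluoro-7-silylethoxy flavone 22 (not isolated)
Conditions: Me3SiCH2CH2OH (4 equiv), NaH (3.5 equiv), THF, 0 °C; then 21, THF–DMF, rt → 55 °C
Reagents that add atoms: 2-(trimethylsilyl)ethanol, C[Si](C)(C)CCO
Why: Twofold intermolecular SNAr, in which C7–F is para and C5–F ortho to the C4 carbonyl, the ether that enters first sits meta to the remaining C–F and stays neutral, so it does not shut ring A down as a phenoxide would, and C2 is shielded from conjugate attack by its aryl group and the C3 prenyl group.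

Step 11
Reactants: 23 2-[4-methoxy-2,5-bis(methoxymethoxy)-3-(3-methylbut-2-enyl)phenyl]-3-(3-methylbut-2-enyl)-5,7-bis[2-(trimethylsilyl)ethoxy]chromen-4-one
Product: 24 5,7-dihydroxy-2-[4-methoxy-2,5-bis(methoxymethoxy)-3-(3-methylbut-2-enyl)phenyl]-3-(3-methylbut-2-enyl)chromen-4-one
Conditions: Bu4NF (1 M in THF), THF, rt → 50 °C; aq NH4Cl
Reagents that add atoms: none
Why: Fluoride-induced desilylative β-fragmentation of aryl 2-(trimethylsilyl)ethyl ethers frees the two ring A phenols, while the MOM ethers, the methyl ether and the alkenes are inert to Bu4NF and ring B stays masked against air oxidation.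

Step 12
Reactants: 24 5,7-dihydroxy-2-[4-methoxy-2,5-bis(methoxymethoxy)-3-(3-methylbut-2-enyl)phenyl]-3-(3-methylbut-2-enyl)chromen-4-one
Product: 25 heteroartonin A, 2-[2,5-dihydroxy-4-methoxy-3-(3-methylbut-2-enyl)phenyl]-5,7-dihydroxy-3-(3-methylbut-2-enyl)chromen-4-one
Conditions: HCl (ca. 0.5 M, from conc. aq HCl), MeOH, 40 °C, Ar
Reagents that add atoms: none
Why: Acid-catalysed acetal exchange (MOM cleavage) in methanol, the usual last step for prenylated polyphenols, is run dilute, warm rather than hot and under argon so that the phenols are freed faster than they can add to protonated prenyl double bonds.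

**Compound list**

1 | 2-methylbut-3-en-2-ol | C=CC(C)(C)O | starting material
2 | triethyl orthoacetate | CCOC(C)(OCC)OCC | starting material
3 | 3-(1-ethoxyethenyloxy)-3-methylbut-1-ene (ketene acetal, not isolated) | C=C(OCC)OC(C)(C)C=C | intermediate
4 | ethyl 5-methylhex-4-enoate | CCOC(=O)CCC=C(C)C | intermediate
5 | N-methoxy-N,5-dimethylhex-4-enamide | CON(C)C(=O)CCC=C(C)C | intermediate
6 | 2-methoxyhydroquinone | COc1cc(O)ccc1O | starting material
7 | 2-methoxy-1,4-bis(methoxymethoxy)benzene | COCOc1ccc(OCOC)c(OC)c1 | intermediate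
8 | [2-methoxy-3,6-bis(methoxymethoxy)phenyl]lithium (not isolated) | [Li]c1c(OCOC)ccc(OCOC)c1OC | intermediate
9 | 2-iodo-3-methoxy-1,4-bis(methoxymethoxy)benzene | COCOc1ccc(OCOC)c(OC)c1I | intermediate
10 | 1-bromo-3-iodo-4-methoxy-2,5-bis(methoxymethoxy)benzene | COCOc1cc(Br)c(OCOC)c(I)c1OC | intermediate
11 | prenyl bromide (1-bromo-3-methylbut-2-ene) | CC(C)=CCBr | starting material
12 | [3-bromo-6-methoxy-2,5-bis(methoxymethoxy)phenyl]magnesium chloride (not isolated) | COCOc1cc(Br)c(OCOC)c([Mg]Cl)c1OC | intermediate
13 | 1-bromo-4-methoxy-2,5-bis(methoxymethoxy)-3-(3-methylbut-2-enyl)benzene | COCOc1cc(Br)c(OCOC)c(CC=C(C)C)c1OC | intermediate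
14 | [4-methoxy-2,5-bis(methoxymethoxy)-3-(3-methylbut-2-enyl)phenyl]lithium (not isolated) | COCOc1cc([Li])c(OCOC)c(CC=C(C)C)c1OC | intermediate
15 | 1-[4-methoxy-2,5-bis(methoxymethoxy)-3-(3-methylbut-2-enyl)phenyl]-5-methylhex-4-en-1-one | CC(C)=CCCC(=O)c1cc(OCOC)c(OC)c(CC=C(C)C)c1OCOC | intermediate
16 | 2,4,6-trifluorobenzoyl chloride | O=C(Cl)c1c(F)cc(F)cc1F | starting material
17 | lithium (Z)-enolate of 15 (not isolated) | CC(C)=CC/C=C(/c1cc(OCOC)c(OC)c(CC=C(C)C)c1OCOC)O[Li] | intermediate
18 | bromomagnesium (Z)-enolate of 15 (not isolated) | CC(C)=CC/C=C(/c1cc(OCOC)c(OC)c(CC=C(C)C)c1OCOC)O[Mg]Br | intermediate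
19 | 1-[4-methoxy-2,5-bis(methoxymethoxy)-3-(3-methylbut-2-enyl)phenyl]-2-(3-methylbut-2-enyl)-3-(2,4,6-trifluorophenyl)propane-1,3-dione (racemic) | CC(C)=CCC(C(=O)c1c(F)cc(F)cc1F)C(=O)c1cc(OCOC)c(OC)c(CC=C(C)C)c1OCOC | intermediate
20 | potassium (Z)-enolate of 19, U-shaped (not isolated) | CC(C)=CC/C(C(=O)c1c(F)cc(F)cc1F)=C(/[O-])c1cc(OCOC)c(OC)c(CC=C(C)C)c1OCOC.[K+] | intermediate
21 | 5,7-difluoro-2-[4-methoxy-2,5-bis(methoxymethoxy)-3-(3-methylbut-2-enyl)phenyl]-3-(3-methylbut-2-enyl)chromen-4-one | CC(C)=CCc1c(-c2cc(OCOC)c(OC)c(CC=C(C)C)c2OCOC)oc2cc(F)cc(F)c2c1=O | intermediate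
22 | 5-fluoro-2-[4-methoxy-2,5-bis(methoxymethoxy)-3-(3-methylbut-2-enyl)phenyl]-3-(3-methylbut-2-enyl)-7-[2-(trimethylsilyl)ethoxy]chromen-4-one (not isolated) | CC(C)=CCc1c(-c2cc(OCOC)c(OC)c(CC=C(C)C)c2OCOC)oc2cc(OCC[Si](C)(C)C)cc(F)c2c1=O | intermediate
23 | 2-[4-methoxy-2,5-bis(methoxymethoxy)-3-(3-methylbut-2-enyl)phenyl]-3-(3-methylbut-2-enyl)-5,7-bis[2-(trimethylsilyl)ethoxy]chromen-4-one | CC(C)=CCc1c(-c2cc(OCOC)c(OC)c(CC=C(C)C)c2OCOC)oc2cc(OCC[Si](C)(C)C)cc(OCC[Si](C)(C)C)c2c1=O | intermediate
24 | 5,7-dihydroxy-2-[4-methoxy-2,5-bis(methoxymethoxy)-3-(3-methylbut-2-enyl)phenyl]-3-(3-methylbut-2-enyl)chromen-4-one | CC(C)=CCc1c(-c2cc(OCOC)c(OC)c(CC=C(C)C)c2OCOC)oc2cc(O)cc(O)c2c1=O | intermediate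
25 | heteroartonin A | COc1c(O)cc(-c2oc3cc(O)cc(O)c3c(=O)c2CC=C(C)C)c(O)c1CC=C(C)C | target

**Count**

Total steps: 12. Longest linear sequence: 10 (steps 3–12, from 6). The side chain (steps 1–2) joins in step 7.

**Steps most likely to fail**

Step 8. The enolate may be acylated on oxygen. Proton exchange between the product and unreacted enolate may stall conversion. MgBr2 may also begin to strip the MOM group ortho to the carbonyl.
The fallback replaces acylation by addition and oxidation. Setting out from 15, lithium enolate 17 is added at –78 °C to 2,4,6-trifluorobenzaldehyde, an aldol addition in which only carbon can bond productively. This should give 3-hydroxy-1-[4-methoxy-2,5-bis(methoxymethoxy)-3-(3-methylbut-2-enyl)phenyl]-2-(3-methylbut-2-enyl)-3-(2,4,6-trifluorophenyl)propan-1-one F1 as a mixture of racemic diastereomers. Dess–Martin periodinane (NaHCO3, CH2Cl2) then oxidises the carbinol, and the route is rejoined at 19.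

Step 10. The second displacement may stall for three reasons. The sodium silylethoxide may fragment on heating (Peterson-type loss of ethene). The fluoride released may prematurely unmask the first-formed ether to a phenoxide that deactivates ring A. The alkoxide may be consumed in reversible opening of ring C at C2.
The fallback uses an oxygen nucleophile that neither heat nor fluoride can unmask, and unmasks it by transition-metal catalysis instead. Setting out from 21, sodium allyloxide (allyl alcohol, NaH, DMF, 60–80 °C) should give 2-[4-methoxy-2,5-bis(methoxymethoxy)-3-(3-methylbut-2-enyl)phenyl]-3-(3-methylbut-2-enyl)-5,7-bis(prop-2-enyloxy)chromen-4-one F2. Pd(PPh3)4 (cat.) with morpholine in THF at rt then removes both allyl groups (Tsuji–Trost-type deallylation by zerovalent palladium). The prenyl groups carry no leaving group and stay, and the route is rejoined at 24.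

Step 12. Brønsted acid may protonate the prenyl double bonds. The freed ortho phenols, above all 2'-OH towards the C3' or C3 prenyl group, may then add to them and form a cyclic ether.
The fallback avoids protic acid altogether and replaces steps 11 and 12. Setting out from 23, Et3SiOTf and 2,2'-bipyridyl (CH2Cl2–MeCN, 0 °C) exchange the two aryl MOM ethers for silyl ethers. This should give 2-[4-methoxy-3-(3-methylbut-2-enyl)-2,5-bis(triethylsilyloxy)phenyl]-3-(3-methylbut-2-enyl)-5,7-bis[2-(trimethylsilyl)ethoxy]chromen-4-one F3. Bu4NF in degassed THF, quenched with AcOH, then removes all four silicon-based groups in one operation and arrives at 25.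

**Further compounds**

F1 | step 8 | 3-hydroxy-1-[4-methoxy-2,5-bis(methoxymethoxy)-3-(3-methylbut-2-enyl)phenyl]-2-(3-methylbut-2-enyl)-3-(2,4,6-trifluorophenyl)propan-1-one (mixture of racemic diastereomers) | CC(C)=CCC(C(O)c1c(F)cc(F)cc1F)C(=O)c1cc(OCOC)c(OC)c(CC=C(C)C)c1OCOC
F2 | step 10 | 2-[4-methoxy-2,5-bis(methoxymethoxy)-3-(3-methylbut-2-enyl)phenyl]-3-(3-methylbut-2-enyl)-5,7-bis(prop-2-enyloxy)chromen-4-one | CC(C)=CCc1c(-c2cc(OCOC)c(OC)c(CC=C(C)C)c2OCOC)oc2cc(OCC=C)cc(OCC=C)c2c1=O
F3 | step 12 | 2-[4-methoxy-3-(3-methylbut-2-enyl)-2,5-bis(triethylsilyloxy)phenyl]-3-(3-methylbut-2-enyl)-5,7-bis[2-(trimethylsilyl)ethoxy]chromen-4-one | CC(C)=CCc1c(-c2cc(O[Si](CC)(CC)CC)c(OC)c(CC=C(C)C)c2O[Si](CC)(CC)CC)oc2cc(OCC[Si](C)(C)C)cc(OCC[Si](C)(C)C)c2c1=O
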